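**Plan**

1. Core numbering used throughout: C1 acyl-bearing bridgehead, C2–C4 ring A, C5 second bridgehead, C6–C8 ring B (C7 prenyl, C8 methyl/homogeranyl), C9 bridging ketone. Ring A (C1–C2–C3–C4–C5–C9) is a 1,3-dicarbonyl bridge over ring B whose C4 carbonyl sits between vinylic C3 and C5, the only readily enolised carbon beside the C9 ketone, so C4 can enter as CO between a C3 vinyl–palladium and the C5 enolate.
2. Retrosynthesis: remove the C2 oxygen (enolised diketone to C2=C3 enone); cut C3–C4 and C4–C5 together, C4 leaving as CO, to a ring B diketone with a (Z)-2-iodovinyl group on C1; cut C1–C2, C1–acyl and C8–homogeranyl back to (R)-3-methyl-4-prenylcyclohexenone, itself from 5-methylhex-4-enal and methyl vinyl ketone.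
3. Forward: ring B first (Michael addition, aldol condensation); C8 and the C1 acyl group in one pot; the C1 two-carbon unit as an alkyne, trimmed to the Z-iodoalkene; ring A by carbonylative closure; C2 oxygenated last.
4. Stereochemistry: C7 from the (R)-diarylprolinol ether catalyst; C8 by cuprate addition anti to the C7 prenyl group; C1 by axial alkynylation of the diketonate anti to that prenyl group; C5 dictated by C1 in the ring closure.
5. A β-iodo enol ether on C1 would carry the C2 oxygen through the closure, but with iodine cis to C1 it is only reachable by electrophilic iodo-alkoxylation, which the three trisubstituted alkenes would not survive. The Z-iodoalkene (iodoalkyne, then diimide) is alkene-safe, and C2 is then oxygenated by nucleophilic borylation.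

Key step: step 13

Remark: 5-methylhex-4-enal (1) is taken as a purchasable aldehyde; the target is an enolised 1,3-diketone drawn as its C4-enol tautomer, into which the synthetic diketone should equilibrate.

**Route**

Step 1
Reactants: 1 5-methylhex-4-enal; 2 but-3-en-2-one (methyl vinyl ketone)
Product: 3 (2R)-2-(3-methylbut-2-en-1-yl)-5-oxohexanal
Conditions: (R)-2-[methoxy(diphenyl)methyl]pyrrolidine (5 mol%), ethyl 3,4-dihydroxybenzoate (20 mol%), neat, 4 °C
Reagents that add atoms: none
Why: Enamine-catalysed Michael addition of an aldehyde to an enone, in which the diphenyl(methoxy)methyl group of the (R)-catalyst shields one face of the E-enamine so that the new C–C bond should give the (R)-configured α-carbon (the future C7).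

Step 2
Reactants: 3 (2R)-2-prenyl-5-oxohexanal
Product: 4 (4R)-4-(3-methylbut-2-en-1-yl)cyclohex-2-en-1-one
Conditions: LiOH, i-PrOH, rt
Reagents that add atoms: none
Why: Intramolecular aldol condensation of the methyl ketone onto the aldehyde closes ring B, and the mild hydroxide conditions should not erode the γ-stereocentre.

Step 3
Reactants: 4 (4R)-4-prenylcyclohex-2-enone
Product: 5 trimethyl{[(3R,4R)-3-methyl-4-(3-methylbut-2-en-1-yl)cyclohex-1-en-1-yl]oxy}silane
Conditions: Me2CuLi, TMSCl, Et2O/THF, −78 °C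
Reagents that add atoms: lithium dimethylcuprate, [Li+].C[Cu-]C; chlorotrimethylsilane, C[Si](C)(C)Cl
Why: TMSCl-accelerated Gilman cuprate 1,4-addition trans to the prenyl group with in situ O-silylation gives a regiodefined silyl enol ether (the new methyl-bearing centre is removed again in step 4).

Step 4
Reactants: 5 silyl enol ether
Product: 6 (4R)-3-methyl-4-(3-methylbut-2-en-1-yl)cyclohex-2-en-1-one
Conditions: Pd(OAc)2 (10 mol%), O2 (1 atm), DMSO, rt
Reagents that add atoms: none
Why: Saegusa–Ito dehydrogenation (palladium enolate, β-hydride elimination, O2 as terminal oxidant) should restore the enone regiospecifically toward the methyl-bearing carbon and leave the prenyl-bearing centre untouched.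

Step 5
Reactants: 7 geranyl bromide
Product: 8 [(3E)-4,8-dimethylnona-3,7-dien-1-yl](dimethyl)(propan-2-yloxy)silane
Conditions: i-PrOMe2SiCH2MgCl (1.3 equiv), Li2CuCl4 (3 mol%), THF, −78 → 0 °C
Reagents that add atoms: (isopropoxydimethylsilyl)methylmagnesium chloride, CC(C)O[Si](C)(C)C[Mg]Cl
Why: Kochi-type Li2CuCl4-catalysed coupling of a primary Grignard reagent with the allylic bromide at the α-carbon adds the silylmethyl one-carbon unit and keeps the E alkene.

Step 6
Reactants: 8 homogeranyl alkoxysilane
Product: 9 homogeraniol, (3E)-4,8-dimethylnona-3,7-dien-1-ol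
Conditions: H2O2 (30%), KF, KHCO3, THF/MeOH, rt
Reagents that add atoms: hydrogen peroxide, OO
Why: Tamao oxidation converts the C–Si bond of the alkoxysilane into C–OH and does not touch trisubstituted alkenes.

Step 7
Reactants: 9 homogeraniol
Product: 10 homogeranyl iodide, (6E)-9-iodo-2,6-dimethylnona-2,6-diene
Conditions: I2, PPh3, imidazole, CH2Cl2, 0 °C
Reagents that add atoms: iodine, II
Why: Appel-type iodination of the primary alcohol by SN2 displacement of the oxyphosphonium intermediate.

Step 8
Reactants: 10 homogeranyl iodide; 6 (4R)-3-methyl-4-prenylcyclohex-2-enone; 11 2-methylpropanal (isobutyraldehyde)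
Product: 14 (3R,4R)-3-[(3E)-4,8-dimethylnona-3,7-dien-1-yl]-2-(1-hydroxy-2-methylpropyl)-3-methyl-4-(3-methylbut-2-en-1-yl)cyclohexan-1-one (epimer mixture at ring C2 plus carbinol carbon), via homogeranyllithium 12 (not isolated), via lithium enolate 13 (not isolated)
Conditions: 10 (2.2 equiv), t-BuLi (4.4 equiv), Et2O, −78 °C; CuI (1.1 equiv), −40 °C; 6, −78 → −20 °C; 11, −78 °C; aq. NH4Cl
Reagents that add atoms: none
Why: Iodine–lithium exchange and Gilman cuprate 1,4-addition to the β-methyl enone anti to the prenyl group set the C8 quaternary centre (homogeranyl trans, methyl cis to prenyl), and the regiodefined lithium enolate is trapped at C1 in an aldol addition (tandem conjugate addition–aldol).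

Step 9
Reactants: 14 aldol adduct
Product: 15 (3R,4R)-3-[(3E)-4,8-dimethylnona-3,7-dien-1-yl]-3-methyl-4-(3-methylbut-2-en-1-yl)-2-(2-methylpropanoyl)cyclohexan-1-one (C2 epimers and enol forms)
Conditions: IBX, EtOAc, 77 °C
Reagents that add atoms: none
Why: IBX oxidation of a β-hydroxy ketone to the 1,3-diketone, which erases both uncontrolled centres of 14 and does not affect the alkenes.

Step 10
Reactants: 15 ring B 1,3-diketone; 16 1-[(trimethylsilyl)ethynyl]-1,2-benziodoxol-3(1H)-one (TMS-EBX)
Product: 18 (2S,3R,4R)-3-[(3E)-4,8-dimethylnona-3,7-dien-1-yl]-2-ethynyl-3-methyl-4-(3-methylbut-2-en-1-yl)-2-(2-methylpropanoyl)cyclohexan-1-one, via ethynylbenziodoxolone 17 (not isolated)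
Conditions: Bu4NF (1.3 equiv), THF, −78 °C; then 16, −78 °C → rt
Reagents that add atoms: none
Why: Electrophilic alkynylation of a 1,3-dicarbonyl enolate by the ethynyl iodane freed with fluoride (conjugate addition, α-elimination, 1,2-hydrogen shift); the diketonate should be attacked axially on the face anti to the C7 prenyl group and the axial C8 methyl, placing the ethynyl group cis to the homogeranyl chain.

Step 11
Reactants: 18 C1-ethynyl diketone
Product: 19 (2R,3R,4R)-3-[(3E)-4,8-dimethylnona-3,7-dien-1-yl]-2-(iodoethynyl)-3-methyl-4-(3-methylbut-2-en-1-yl)-2-(2-methylpropanoyl)cyclohexan-1-one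
Conditions: NIS (1.1 equiv), AgNO3 (10 mol%), acetone, rt, dark
Reagents that add atoms: N-iodosuccinimide, O=C1CCC(=O)N1I
Why: AgNO3-catalysed C–H iodination of the terminal alkyne through the silver acetylide, which in non-nucleophilic acetone should leave the trisubstituted alkenes alone.

Step 12
Reactants: 19 iodoalkyne
Product: 20 (2S,3R,4R)-3-[(3E)-4,8-dimethylnona-3,7-dien-1-yl]-2-[(Z)-2-iodoethenyl]-3-methyl-4-(3-methylbut-2-en-1-yl)-2-(2-methylpropanoyl)cyclohexan-1-one
Conditions: 2-nitrobenzenesulfonohydrazide, Et3N, THF/i-PrOH, rt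
Reagents that add atoms: none
Why: Diimide syn-reduction of a 1-iodoalkyne gives the Z-iodoalkene, with iodine cis to C1; diimide reduces neither trisubstituted alkenes nor ketones.

Step 13
Reactants: 20 ring B diketone with (Z)-2-iodovinyl on C1; 21 carbon monoxide
Product: 22 (1R,5R,7S,8R)-8-[(3E)-4,8-dimethylnona-3,7-dien-1-yl]-8-methyl-7-(3-methylbut-2-en-1-yl)-1-(2-methylpropanoyl)bicyclo[3.3.1]non-2-ene-4,9-dione
Conditions: Pd2(dba)3 (5 mol%), Xantphos (12 mol%), CO (1 atm), K3PO4 (3 equiv), toluene, 80 °C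
Reagents that add atoms: none
Why: Proposed new method: zerovalent palladium should insert into the C3–I bond with retention of the Z geometry, CO insertion should give the C4 acyl–palladium held cis to C1, phosphate should form the C9 enolate at C5, and C–C reductive elimination from the acyl(enolate)palladium should make C4–C5; the closest known reactions are the intermolecular palladium-catalysed carbonylative α-arylation of ketones to 1,3-diketones and the intramolecular palladium-catalysed α-alkenylation of ketones with vinyl halides. Ring A closes as a six-membered ring by 6-exo-trig attack of C5 on the acyl carbon (carbonyl oxygen exocyclic), giving the bridged bicyclo[3.3.1]nonane. The new C5 stereocentre is fixed by C1, because the acyl chain hangs from the axial C1 substituent and can only reach the same face of ring B, so C5–C4 forms cis to C1–C2. The step needs CO insertion to outrun direct enolate vinylation (which would give a bicyclo[3.2.1]octenone), which the CO atmosphere and slow phosphate-limited enolisation should secure, and C- rather than O-acylation, which carbon-bound palladium enolates under a wide-bite-angle diphosphine should favour. C5 is the only readily enolised carbon because C1 is quaternary and the isopropyl methine is hindered, and the Z geometry puts the acyl group within reach of C5 once ring B adopts the chair with the C1 vinyl group axial.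

Step 14
Reactants: 22 bicyclic enedione
Product: 24 (1S,5R,7S,8R)-8-[(3E)-4,8-dimethylnona-3,7-dien-1-yl]-2-hydroxy-8-methyl-7-(3-methylbut-2-en-1-yl)-1-(2-methylpropanoyl)bicyclo[3.3.1]nonane-4,9-dione (C2 epimers), via β-boryl ketone 23 (not isolated)
Conditions: B2pin2, CuCl (5 mol%), DPEphos (5 mol%), NaOt-Bu (5 mol%), MeOH (2 equiv), THF, rt; then H2O2 (30%), pH 7 phosphate buffer, 0 °C
Reagents that add atoms: hydrogen peroxide, OO
Why: Copper-catalysed conjugate borylation of the enone at C2 followed by C–B oxidation with retention; the neutral buffer is chosen so that the β-ketol should not undergo retro-aldol cleavage, and the C2 configuration is immaterial.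

Step 15
Reactants: 24 β-ketol
Product: 25 (1R,5R,7S,8R)-8-[(3E)-4,8-dimethylnona-3,7-dien-1-yl]-4-hydroxy-8-methyl-7-(3-methylbut-2-en-1-yl)-1-(2-methylpropanoyl)bicyclo[3.3.1]non-3-ene-2,9-dione
Conditions: Dess–Martin periodinane (1.2 equiv), CH2Cl2, 0 °C
Reagents that add atoms: none
Why: Dess–Martin oxidation of the secondary alcohol gives the 1,3-diketone, which should enolise to the target tautomer; no stereocentre is touched and the alkenes are inert.

**Compound list**

1 | 5-methylhex-4-enal | CC(C)=CCCC=O | starting material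
2 | but-3-en-2-one (methyl vinyl ketone) | CC(=O)C=C | starting material
3 | (2R)-2-(3-methylbut-2-en-1-yl)-5-oxohexanal | O=C[C@@H](CC=C(C)C)CCC(C)=O | intermediate
4 | (4R)-4-(3-methylbut-2-en-1-yl)cyclohex-2-en-1-one | O=C1C=C[C@@H](CC=C(C)C)CC1 | intermediate
5 | trimethyl{[(3R,4R)-3-methyl-4-(3-methylbut-2-en-1-yl)cyclohex-1-en-1-yl]oxy}silane (3,4-trans) | C[Si](C)(C)OC1=C[C@H](C)[C@@H](CC=C(C)C)CC1 | intermediate
6 | (4R)-3-methyl-4-(3-methylbut-2-en-1-yl)cyclohex-2-en-1-one | CC1=CC(=O)CC[C@@H]1CC=C(C)C | intermediate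
7 | geranyl bromide, (2E)-1-bromo-3,7-dimethylocta-2,6-diene | CC(C)=CCC/C(C)=C/CBr | starting material
8 | [(3E)-4,8-dimethylnona-3,7-dien-1-yl](dimethyl)(propan-2-yloxy)silane | CC(C)=CCC/C(C)=C/CC[Si](C)(C)OC(C)C | intermediate
9 | homogeraniol, (3E)-4,8-dimethylnona-3,7-dien-1-ol | CC(C)=CCC/C(C)=C/CCO | intermediate
10 | homogeranyl iodide, (6E)-9-iodo-2,6-dimethylnona-2,6-diene | CC(C)=CCC/C(C)=C/CCI | intermediate
11 | 2-methylpropanal (isobutyraldehyde) | CC(C)C=O | starting material
12 | homogeranyllithium, [(3E)-4,8-dimethylnona-3,7-dien-1-yl]lithium | [Li]CC/C=C(C)/CCC=C(C)C | intermediate (not isolated)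
13 | lithium (3R,4R)-3-[(3E)-4,8-dimethylnona-3,7-dien-1-yl]-3-methyl-4-(3-methylbut-2-en-1-yl)cyclohex-1-en-1-olate | CC(C)=CCC/C(C)=C/CC[C@]1(C)[C@@H](CC=C(C)C)CCC(O[Li])=C1 | intermediate (not isolated)
14 | (3R,4R)-3-[(3E)-4,8-dimethylnona-3,7-dien-1-yl]-2-(1-hydroxy-2-methylpropyl)-3-methyl-4-(3-methylbut-2-en-1-yl)cyclohexan-1-one, epimers at C2 and the carbinol carbon | CC(C)=CCC/C(C)=C/CC[C@]1(C)[C@@H](CC=C(C)C)CCC(=O)C1C(O)C(C)C | intermediate
15 | (3R,4R)-3-[(3E)-4,8-dimethylnona-3,7-dien-1-yl]-3-methyl-4-(3-methylbut-2-en-1-yl)-2-(2-methylpropanoyl)cyclohexan-1-one, C2 epimers and enol forms | CC(C)=CCC/C(C)=C/CC[C@]1(C)[C@@H](CC=C(C)C)CCC(=O)C1C(=O)C(C)C | intermediate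
16 | 1-[(trimethylsilyl)ethynyl]-1,2-benziodoxol-3(1H)-one (TMS-EBX) | C[Si](C)(C)C#CI1OC(=O)c2ccccc12 | starting material
17 | 1-ethynyl-1,2-benziodoxol-3(1H)-one (ethynylbenziodoxolone) | C#CI1OC(=O)c2ccccc12 | intermediate (not isolated)
18 | (2S,3R,4R)-3-[(3E)-4,8-dimethylnona-3,7-dien-1-yl]-2-ethynyl-3-methyl-4-(3-methylbut-2-en-1-yl)-2-(2-methylpropanoyl)cyclohexan-1-one | CC(C)=CCC/C(C)=C/CC[C@]1(C)[C@@H](CC=C(C)C)CCC(=O)[C@]1(C(=O)C(C)C)C#C | intermediate
19 | (2R,3R,4R)-3-[(3E)-4,8-dimethylnona-3,7-dien-1-yl]-2-(iodoethynyl)-3-methyl-4-(3-methylbut-2-en-1-yl)-2-(2-methylpropanoyl)cyclohexan-1-one | CC(C)=CCC/C(C)=C/CC[C@]1(C)[C@@H](CC=C(C)C)CCC(=O)[C@]1(C(=O)C(C)C)C#CI | intermediate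
20 | (2S,3R,4R)-3-[(3E)-4,8-dimethylnona-3,7-dien-1-yl]-2-[(Z)-2-iodoethenyl]-3-methyl-4-(3-methylbut-2-en-1-yl)-2-(2-methylpropanoyl)cyclohexan-1-one | CC(C)=CCC/C(C)=C/CC[C@]1(C)[C@@H](CC=C(C)C)CCC(=O)[C@]1(C(=O)C(C)C)/C=C\I | intermediate
21 | carbon monoxide | [C-]#[O+] | starting material
22 | (1R,5R,7S,8R)-8-[(3E)-4,8-dimethylnona-3,7-dien-1-yl]-8-methyl-7-(3-methylbut-2-en-1-yl)-1-(2-methylpropanoyl)bicyclo[3.3.1]non-2-ene-4,9-dione | CC(C)=CCC/C(C)=C/CC[C@]1(C)[C@@H](CC=C(C)C)C[C@H]2C(=O)[C@]1(C(=O)C(C)C)C=CC2=O | intermediate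
23 | (1R,5R,7S,8R)-8-[(3E)-4,8-dimethylnona-3,7-dien-1-yl]-8-methyl-7-(3-methylbut-2-en-1-yl)-1-(2-methylpropanoyl)-2-(4,4,5,5-tetramethyl-1,3,2-dioxaborolan-2-yl)bicyclo[3.3.1]nonane-4,9-dione, C2 epimers | CC(C)=CCC/C(C)=C/CC[C@]1(C)[C@@H](CC=C(C)C)C[C@H]2C(=O)[C@]1(C(=O)C(C)C)C(B1OC(C)(C)C(C)(C)O1)CC2=O | intermediate (not isolated)
24 | (1S,5R,7S,8R)-8-[(3E)-4,8-dimethylnona-3,7-dien-1-yl]-2-hydroxy-8-methyl-7-(3-methylbut-2-en-1-yl)-1-(2-methylpropanoyl)bicyclo[3.3.1]nonane-4,9-dione, C2 epimers | CC(C)=CCC/C(C)=C/CC[C@]1(C)[C@@H](CC=C(C)C)C[C@H]2C(=O)[C@]1(C(=O)C(C)C)C(O)CC2=O | intermediate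
25 | (1R,5R,7S,8R)-8-[(3E)-4,8-dimethylnona-3,7-dien-1-yl]-4-hydroxy-8-methyl-7-(3-methylbut-2-en-1-yl)-1-(2-methylpropanoyl)bicyclo[3.3.1]non-3-ene-2,9-dione | CC(C)=CCC/C(C)=C/CC[C@]1(C)[C@@H](CC=C(C)C)C[C@H]2C(=O)[C@]1(C(=O)C(C)C)C(=O)C=C2O | target

**Count**

Total step count: 15. Longest linear sequence: 12 steps (steps 1–4 and 8–15; the homogeranyl branch, steps 5–7, joins at step 8).

**Steps most likely to fail**

Step 13. The carbonylative closure may fail in three ways. CO insertion may lose out to direct enolate vinylation. The acyl–palladium may be captured through the enolate oxygen to give an enol lactone. The acryloyl–palladium may isomerise from Z to E before the ring closes. The fallback sets out from 20 and separates carbonylation from ring closure with known reactions. Palladium-catalysed aryloxycarbonylation of the alkenyl iodide with 2,4,6-trichlorophenyl formate as CO and phenol source (Pd(OAc)2, Xantphos, Et3N, toluene, rt), which keeps the alkene geometry, would give the activated ester 2,4,6-trichlorophenyl (2Z)-3-{(1S,2R,3R)-2-[(3E)-4,8-dimethylnona-3,7-dien-1-yl]-2-methyl-3-(3-methylbut-2-en-1-yl)-1-(2-methylpropanoyl)-6-oxocyclohexyl}prop-2-enoate F1. A classical intramolecular Claisen acylation of the C5 lithium enolate on this aryl ester (LiN(SiMe3)2, THF, −78 °C), made irreversible by the non-nucleophilic trichlorophenoxide, would then close ring A and return to the route at 22.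

Step 10. Attack of the congested diketonate on the ethynyl iodane may be slower than decomposition of the reagent, or the two faces of C1 may not be discriminated well enough. The fallback sets out from 15 and uses ligand coupling at tetravalent lead, a reaction known to alkynylate 1,3-dicarbonyl compounds at crowded carbons. [2-(Trimethylsilyl)ethynyl]lead triacetate, generated from trimethyl[(trimethylsilyl)ethynyl]stannane and Pb(OAc)4 in CHCl3, would give (2R,3R,4R)-3-[(3E)-4,8-dimethylnona-3,7-dien-1-yl]-3-methyl-4-(3-methylbut-2-en-1-yl)-2-(2-methylpropanoyl)-2-[(trimethylsilyl)ethynyl]cyclohexan-1-one F2. Desilylation with Bu4NF buffered by AcOH would return to the route at 18.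

Step 14. Borylcopper addition at the neopentyl-like C2 may be sluggish, the catalytic alkoxide may open the non-enolisable 1,3-diketone by retro-Claisen cleavage, or the β-ketol may fragment by retro-aldol reaction during C–B oxidation. The fallback sets out from 22. Weitz–Scheffer epoxidation (t-BuOOH, DBU, CH2Cl2) would give the 2,3-epoxide of 22 F3. The known isomerisation of α,β-epoxy ketones to 1,3-diketones with zerovalent palladium (Pd(PPh3)4, 1,2-bis(diphenylphosphino)ethane, toluene, 80 °C) would then lead directly to 25, bypassing 24.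

**Further compounds**

F1 | step 13 | 2,4,6-trichlorophenyl (2Z)-3-{(1S,2R,3R)-2-[(3E)-4,8-dimethylnona-3,7-dien-1-yl]-2-methyl-3-(3-methylbut-2-en-1-yl)-1-(2-methylpropanoyl)-6-oxocyclohexyl}prop-2-enoate | CC(C)=CCC/C(C)=C/CC[C@]1(C)[C@@H](CC=C(C)C)CCC(=O)[C@]1(C(=O)C(C)C)/C=C\C(=O)Oc1c(Cl)cc(Cl)cc1Cl
F2 | step 10 | (2R,3R,4R)-3-[(3E)-4,8-dimethylnona-3,7-dien-1-yl]-3-methyl-4-(3-methylbut-2-en-1-yl)-2-(2-methylpropanoyl)-2-[(trimethylsilyl)ethynyl]cyclohexan-1-one | CC(C)=CCC/C(C)=C/CC[C@]1(C)[C@@H](CC=C(C)C)CCC(=O)[C@]1(C(=O)C(C)C)C#C[Si](C)(C)C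
F3 | step 14 | 2,3-epoxide of 22 (2,3-epoxy-8-homogeranyl-8-methyl-7-prenyl-1-(2-methylpropanoyl)bicyclo[3.3.1]nonane-4,9-dione, epoxide face not assigned) | CC(C)=CCC/C(C)=C/CC[C@]1(C)[C@@H](CC=C(C)C)C[C@H]2C(=O)[C@]1(C(=O)C(C)C)C1OC1C2=O
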